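The plan rests on cutting ring C at C8–C8a, which leads back to a naphthalene (rings A and B) carrying a four-carbon amino methoxy squarate unit on C4b. The feature exploited is the unbroken run O, N, OMe, O on C5, C6, C7 and C8 of ring C, fused to the C4b=C8a edge of ring B: it maps onto a squarate that already holds nitrogen and methoxy in their final places. In one thermal operation a 4-naphthyl-4-hydroxycyclobutenone opens to a vinylketene, closes onto C8a and, after oxidation, gives ring C as the 5,8-quinone. The precursor is that cyclobutenone, with the L-prolinate on C3 and methoxy on C2, made from a bromonaphthalene whose bromine is placed by construction.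

Key step: step 8

Numbering: phenanthrene numbering is used for all tricyclic compounds (ring A = C1–C4, C4a, C10a; ring B = C4a, C4b, C8a, C9, C10, C10a; ring C = C4b, C5–C8, C8a).

Assumption 1: the 1,10-diol freed in the last step is taken to rest as the C9H2/C10 ketone tautomer drawn for the target, held by the hydrogen bond from the C1 hydroxyl.

Assumption 2: the (S)-prolinate is taken to favour methyl delivery to the C5 face that gives 5R. The sense of this bias cannot be predicted with confidence, but the two C5 epimers are diastereomers, so 5R material can be isolated pure either way, and a reversed bias is answered by the D-proline series given at the end.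

Assumption 3: the N,O-acetal is taken to settle, through reversible iminium formation, in the natural configuration, with the aminal hydrogen cis to the C5 methyl (methyl on the convex face of the fused oxazolidine–pyrrolidine).

Step 1
Reactants: 1 3-(benzyloxy)phenylacetic acid
Product: 2 2-[5-(benzyloxy)-2-bromophenyl]acetic acid
Conditions: NBS, MeCN, rt, dark
Reagents that add atoms: N-bromosuccinimide, O=C1CCC(=O)N1Br
Why: Electrophilic aromatic bromination with NBS in acetonitrile goes para to the benzyloxy group (ortho to the CH2CO2H arm), as is usual for 3-alkoxyphenylacetic acids, which fixes bromine on the future C4b before ring A exists, so that no later halogenation has to choose between two electron-rich rings.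

Step 2
Reactants: 2 2-[5-(benzyloxy)-2-bromophenyl]acetic acid; 3 Meldrum's acid (2,2-dimethyl-1,3-dioxane-4,6-dione)
Product: 5 methyl 4-[5-(benzyloxy)-2-bromophenyl]-3-oxobutanoate, via acyl Meldrum's acid 4 (not isolated)
Conditions: DCC, DMAP (cat.), CH2Cl2, 0 °C to rt; filter; then MeOH, reflux
Reagents that add atoms: methanol, CO
Why: Carbodiimide-mediated C-acylation of Meldrum's acid followed by methanolysis of the acyl Meldrum's acid (loss of acetone and CO2) is the standard two-carbon homologation of a carboxylic acid to its β-keto ester.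

Step 3
Reactants: 5 methyl 4-[5-(benzyloxy)-2-bromophenyl]-3-oxobutanoate
Product: 7 (E)-4-[5-(benzyloxy)-2-bromophenyl]-3-methoxybut-2-enoic acid, via enol ether ester 6 (not isolated)
Conditions: HC(OMe)3, H2SO4 (cat.), MeOH, rt; then aq. NaOH, 60 °C; then cold 1 M HCl to pH 3
Reagents that add atoms: trimethyl orthoformate, COC(OC)OC; sodium hydroxide, [Na+].[OH-]
Why: Acid-catalysed enol etherification of a β-keto ester with trimethyl orthoformate gives the (E)-β-methoxy enoate, in which the carboxyl carbon is cis to the arylmethyl group, and this vinylogous carbonate survives the saponification that follows in the same flask (any β,γ-unsaturated isomer would converge in step 4).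

Step 4
Reactants: 7 (E)-4-[5-(benzyloxy)-2-bromophenyl]-3-methoxybut-2-enoic acid
Product: 10 8-(benzyloxy)-5-bromo-3-methoxynaphthalen-1-ol, via dienylketene 8 (not isolated), via naphthyl acetate 9 (not isolated)
Conditions: Ac2O, NaOAc, 130 °C; evaporate; then K2CO3 (cat.), degassed MeOH, rt, N2; aq. NH4Cl
Reagents that add atoms: none
Why: Under the acetic anhydride/sodium acetate conditions of the Stobbe naphthol synthesis the acid is dehydrated to dienylketene 8, which undergoes 6π electrocyclisation (formally an intramolecular Friedel–Crafts acylation) onto the only free ortho carbon, the one next to the benzyloxy group, the ring-closed naphthol is trapped in the hot anhydride as acetate 9, which shields it from oxidation, and carbonate-catalysed transesterification in methanol then releases naphthol 10, so ring A is formed with the C3 methoxy group and the free C1 hydroxyl already differentiated.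

Step 5
Reactants: 10 8-(benzyloxy)-5-bromo-3-methoxynaphthalen-1-ol
Product: 11 1,8-bis(benzyloxy)-5-bromo-3-methoxynaphthalene
Conditions: BnBr, K2CO3, DMF, 50 °C, N2
Reagents that add atoms: benzyl bromide, BrCc1ccccc1
Why: Williamson etherification of the naphthoxide with benzyl bromide gives the two peri oxygens (the future O1 and O10) the same hydrogenolysable group.

Step 6
Reactants: 12 dimethyl squarate; 13 L-proline tert-butyl ester
Product: 14 tert-butyl (2S)-1-(2-methoxy-3,4-dioxocyclobut-1-en-1-yl)pyrrolidine-2-carboxylate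
Conditions: MeOH, rt
Reagents that add atoms: none
Why: Addition–elimination of the secondary amine on the vinylogous ester of dimethyl squarate stops after one substitution because the squaramide ester formed is far less electrophilic, and the proline stereocentre is not touched.

Step 7
Reactants: 11 1,8-bis(benzyloxy)-5-bromo-3-methoxynaphthalene; 14 tert-butyl (2S)-1-(2-methoxy-3,4-dioxocyclobut-1-en-1-yl)pyrrolidine-2-carboxylate
Product: 16 tert-butyl (2S)-1-{4-[4,5-bis(benzyloxy)-7-methoxynaphthalen-1-yl]-4-hydroxy-2-methoxy-3-oxocyclobut-1-en-1-yl}pyrrolidine-2-carboxylate (both carbinol epimers), via aryllithium 15 (not isolated)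
Conditions: 11, t-BuLi (2.0 equiv), THF, −78 °C; then cannulated into 14 (1.2 equiv), THF, −78 °C; aq. NH4Cl
Reagents that add atoms: none
Why: Bromine–lithium exchange gives aryllithium 15, which adds 1,2 to the carbonyl next to the amino-bearing carbon because that carbonyl is only a vinylogous ester while the other is a deactivated vinylogous amide, forming the C4b–C5 bond with nitrogen beside the future C5; the new carbinol centre is uncontrolled and does not matter, since it becomes a carbonyl carbon in step 8.

Step 8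
Reactants: 16 tert-butyl (2S)-1-{4-[4,5-bis(benzyloxy)-7-methoxynaphthalen-1-yl]-4-hydroxy-2-methoxy-3-oxocyclobut-1-en-1-yl}pyrrolidine-2-carboxylate
Product: 19 tert-butyl (2S)-1-[1,10-bis(benzyloxy)-3,7-dimethoxy-5,8-dioxo-5,8-dihydrophenanthren-6-yl]pyrrolidine-2-carboxylate, via vinylketene 17 (not isolated), via hydroquinone 18 (not isolated)
Conditions: p-xylene (degassed), 138 °C, dark; cool; then Ag2O, rt
Reagents that add atoms: none
Why: Heating triggers a conrotatory 4π electrocyclic opening of the cyclobutenone to vinylketene 17, whose ketene carbon bonds to C8a of the naphthalene in a thermal (disrotatory) 6π electrocyclisation; tautomerisation gives aminohydroquinone 18, which Ag2O oxidises to quinone 19. The closest known reaction is the Moore–Liebeskind ring expansion of 4-aryl-4-hydroxycyclobutenones to annulated quinones. Ring C, the only ring closed, is formed by this 6π closure, which makes the C8–C8a bond. No stereocentre is created and the carbinol centre is destroyed, so both epimers of 16 converge. The step needs outward rotation of the hydroxyl, the intrinsic torquoselectivity of a donor on the carbinol carbon, which brings the naphthyl group cis to the ketene, and closure at C8a, the only ortho position that carries hydrogen. The order O, N, OMe, O on C5 to C8 is inherited unchanged from the squarate and from the regiochemistry of step 7.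

Step 9
Reactants: 19 tert-butyl (2S)-1-[1,10-bis(benzyloxy)-3,7-dimethoxy-5,8-dioxo-5,8-dihydrophenanthren-6-yl]pyrrolidine-2-carboxylate
Product: 20 tert-butyl (2S)-1-[(5R)-1,10-bis(benzyloxy)-5-hydroxy-3,7-dimethoxy-5-methyl-8-oxo-5,8-dihydrophenanthren-6-yl]pyrrolidine-2-carboxylate
Conditions: MeMgBr (1.5 equiv), THF, −78 °C, dark; aq. NH4Cl at −78 °C; chromatographic separation of the C5 epimers
Reagents that add atoms: methylmagnesium bromide, C[Mg]Br
Why: Grignard 1,2-addition should take the C5 carbonyl, which is a vinylogous ester type ketone and so more electrophilic than the C8 carbonyl, the vinylogous amide partner of N6, and the new C5 stereocentre is set under substrate control by the (S)-prolinate, whose tert-butoxycarbonyl group screens one face of ring C next to C5; as the two C5 epimers are diastereomers, the 5R isomer should be separable by chromatography.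

Step 10
Reactants: 20 tert-butyl (2S)-1-[(5R)-1,10-bis(benzyloxy)-5-hydroxy-3,7-dimethoxy-5-methyl-8-oxo-5,8-dihydrophenanthren-6-yl]pyrrolidine-2-carboxylate
Product: 22 (2S)-1-[(5R)-1,10-bis(benzyloxy)-5-hydroxy-3,7-dimethoxy-5-methyl-8-oxo-5,8-dihydrophenanthren-6-yl]pyrrolidine-2-carboxylic acid, via bis(trimethylsilyl) derivative 21 (not isolated)
Conditions: TMSOTf, 2,6-lutidine, CH2Cl2, 0 °C; then NH4F, MeOH, rt; pH 5 buffer
Reagents that add atoms: none
Why: Silyl triflate cleavage of a tert-butyl ester (loss of isobutene to the trimethylsilyl ester) runs under lutidine-buffered conditions that avoid the protic acid which could ionise the tertiary benzylic C5 carbinol, and fluoride-assisted methanolysis then frees both the acid and the transiently silylated alcohol without touching C5.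

Step 11
Reactants: 22 (2S)-1-[(5R)-1,10-bis(benzyloxy)-5-hydroxy-3,7-dimethoxy-5-methyl-8-oxo-5,8-dihydrophenanthren-6-yl]pyrrolidine-2-carboxylic acid
Product: 24 (5R)-1,10-bis(benzyloxy)-3,7-dimethoxy-5-methylphenanthren-8(5H)-one in which O5 and N6 are joined through C2 (S) of a pyrrolidine whose N1 is N6 (oxazolidine N,O-acetal), via iminium acetate 23 (not isolated)
Conditions: Pb(OAc)4 (1.1 equiv), pyridine, CH2Cl2, 0 °C to rt, dark; aq. NaHCO3
Reagents that add atoms: none
Why: Lead tetraacetate oxidative decarboxylation (Kochi type) of the α-amino acid gives the nitrogen-stabilised cation, iminium 23, which the C5 hydroxyl captures in an oxazolidine-forming N,O-acetalisation; the aminal carbon is set relative to C5, with its hydrogen cis to the C5 methyl so that the methyl lies on the convex face of the fused five-membered rings, and it can equilibrate to this arrangement through the iminium in the acetic acid released.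

Step 12
Reactants: 24 (5R)-1,10-bis(benzyloxy)-3,7-dimethoxy-5-methylphenanthren-8(5H)-one N,O-acetal
Product: 26 CNP0528850.1, via enol tautomer 25 (not isolated)
Conditions: H2 (1 atm), 10% Pd/C, EtOAc, rt
Reagents that add atoms: none
Why: Catalytic hydrogenolysis removes both aryl benzyl ethers without affecting the tetrasubstituted enaminone or the N,O-acetal, and the 10-hydroxy compound 25 set free is the enol of the target and should tautomerise to the C10 ketone with C9H2, held by the hydrogen bond from the C1 hydroxyl.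

Compound list
1 | 3-(benzyloxy)phenylacetic acid | OC(=O)Cc1cccc(OCc2ccccc2)c1 | starting material
2 | 2-[5-(benzyloxy)-2-bromophenyl]acetic acid | OC(=O)Cc1cc(OCc2ccccc2)ccc1Br | intermediate
3 | Meldrum's acid (2,2-dimethyl-1,3-dioxane-4,6-dione) | CC1(C)OC(=O)CC(=O)O1 | starting material
4 | 5-{2-[5-(benzyloxy)-2-bromophenyl]-1-hydroxyethylidene}-2,2-dimethyl-1,3-dioxane-4,6-dione (acyl Meldrum's acid, in situ) | CC1(C)OC(=O)C(=C(O)Cc2cc(OCc3ccccc3)ccc2Br)C(=O)O1 | intermediate
5 | methyl 4-[5-(benzyloxy)-2-bromophenyl]-3-oxobutanoate | COC(=O)CC(=O)Cc1cc(OCc2ccccc2)ccc1Br | intermediate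
6 | methyl (E)-4-[5-(benzyloxy)-2-bromophenyl]-3-methoxybut-2-enoate (in situ) | CO/C(Cc1cc(OCc2ccccc2)ccc1Br)=C/C(=O)OC | intermediate
7 | (E)-4-[5-(benzyloxy)-2-bromophenyl]-3-methoxybut-2-enoic acid | CO/C(Cc1cc(OCc2ccccc2)ccc1Br)=C/C(=O)O | intermediate
8 | 4-[5-(benzyloxy)-2-bromophenyl]-3-methoxybuta-1,3-dien-1-one (dienylketene, in situ) | O=C=CC(OC)=Cc1cc(OCc2ccccc2)ccc1Br | intermediate
9 | 8-(benzyloxy)-5-bromo-3-methoxynaphthalen-1-yl acetate (in situ) | COc1cc(OC(C)=O)c2c(OCc3ccccc3)ccc(Br)c2c1 | intermediate
10 | 8-(benzyloxy)-5-bromo-3-methoxynaphthalen-1-ol | COc1cc(O)c2c(OCc3ccccc3)ccc(Br)c2c1 | intermediate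
11 | 1,8-bis(benzyloxy)-5-bromo-3-methoxynaphthalene | COc1cc(OCc2ccccc2)c2c(OCc3ccccc3)ccc(Br)c2c1 | intermediate
12 | dimethyl squarate (3,4-dimethoxycyclobut-3-ene-1,2-dione) | COC1=C(OC)C(=O)C1=O | starting material
13 | L-proline tert-butyl ester | CC(C)(C)OC(=O)[C@@H]1CCCN1 | starting material
14 | tert-butyl (2S)-1-(2-methoxy-3,4-dioxocyclobut-1-en-1-yl)pyrrolidine-2-carboxylate | COC1=C(N2CCC[C@H]2C(=O)OC(C)(C)C)C(=O)C1=O | intermediate
15 | [4,5-bis(benzyloxy)-7-methoxynaphthalen-1-yl]lithium (in situ) | [Li]c1ccc(OCc2ccccc2)c2c(OCc3ccccc3)cc(OC)cc12 | intermediate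
16 | tert-butyl (2S)-1-{4-[4,5-bis(benzyloxy)-7-methoxynaphthalen-1-yl]-4-hydroxy-2-methoxy-3-oxocyclobut-1-en-1-yl}pyrrolidine-2-carboxylate (both carbinol epimers) | COC1=C(N2CCC[C@H]2C(=O)OC(C)(C)C)C(O)(c2ccc(OCc3ccccc3)c3c(OCc4ccccc4)cc(OC)cc23)C1=O | intermediate
17 | tert-butyl (2S)-1-{1-[4,5-bis(benzyloxy)-7-methoxynaphthalen-1-yl]-1-hydroxy-3-methoxy-4-oxobuta-1,3-dien-2-yl}pyrrolidine-2-carboxylate (vinylketene, in situ) | O=C=C(OC)C(N1CCC[C@H]1C(=O)OC(C)(C)C)=C(O)c1ccc(OCc2ccccc2)c2c(OCc3ccccc3)cc(OC)cc12 | intermediate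
18 | tert-butyl (2S)-1-[1,10-bis(benzyloxy)-5,8-dihydroxy-3,7-dimethoxyphenanthren-6-yl]pyrrolidine-2-carboxylate (hydroquinone, in situ) | COc1c(N2CCC[C@H]2C(=O)OC(C)(C)C)c(O)c2c(cc(OCc3ccccc3)c3c(OCc4ccccc4)cc(OC)cc32)c1O | intermediate
19 | tert-butyl (2S)-1-[1,10-bis(benzyloxy)-3,7-dimethoxy-5,8-dioxo-5,8-dihydrophenanthren-6-yl]pyrrolidine-2-carboxylate | COC1=C(N2CCC[C@H]2C(=O)OC(C)(C)C)C(=O)c2c(cc(OCc3ccccc3)c3c(OCc4ccccc4)cc(OC)cc32)C1=O | intermediate
20 | tert-butyl (2S)-1-[(5R)-1,10-bis(benzyloxy)-5-hydroxy-3,7-dimethoxy-5-methyl-8-oxo-5,8-dihydrophenanthren-6-yl]pyrrolidine-2-carboxylate | COC1=C(N2CCC[C@H]2C(=O)OC(C)(C)C)[C@](C)(O)c2c(cc(OCc3ccccc3)c3c(OCc4ccccc4)cc(OC)cc32)C1=O | intermediate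
21 | trimethylsilyl (2S)-1-[(5R)-1,10-bis(benzyloxy)-3,7-dimethoxy-5-methyl-8-oxo-5-(trimethylsilyloxy)-5,8-dihydrophenanthren-6-yl]pyrrolidine-2-carboxylate (in situ) | COC1=C(N2CCC[C@H]2C(=O)O[Si](C)(C)C)[C@](C)(O[Si](C)(C)C)c2c(cc(OCc3ccccc3)c3c(OCc4ccccc4)cc(OC)cc32)C1=O | intermediate
22 | (2S)-1-[(5R)-1,10-bis(benzyloxy)-5-hydroxy-3,7-dimethoxy-5-methyl-8-oxo-5,8-dihydrophenanthren-6-yl]pyrrolidine-2-carboxylic acid | COC1=C(N2CCC[C@H]2C(O)=O)[C@](C)(O)c2c(cc(OCc3ccccc3)c3c(OCc4ccccc4)cc(OC)cc32)C1=O | intermediate
23 | 1-[(5R)-1,10-bis(benzyloxy)-5-hydroxy-3,7-dimethoxy-5-methyl-8-oxo-5,8-dihydrophenanthren-6-yl]-3,4-dihydro-2H-pyrrol-1-ium acetate (in situ) | COC1=C([N+]2=CCCC2)[C@](C)(O)c2c(cc(OCc3ccccc3)c3c(OCc4ccccc4)cc(OC)cc32)C1=O.CC(=O)[O-] | intermediate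
24 | (5R)-1,10-bis(benzyloxy)-3,7-dimethoxy-5-methylphenanthren-8(5H)-one with O5 and N6 joined through C2 (S) of a pyrrolidine whose N1 is N6 (oxazolidine N,O-acetal, aminal H cis to the C5 methyl) | COC1=C2N3CCC[C@@H]3O[C@]2(C)c2c(cc(OCc3ccccc3)c3c(OCc4ccccc4)cc(OC)cc23)C1=O | intermediate
25 | 1,10-dihydroxy analogue of 24 (enol tautomer of the target, in situ) | COC1=C2N3CCC[C@@H]3O[C@]2(C)c2c(cc(O)c3c(O)cc(OC)cc23)C1=O | intermediate
26 | CNP0528850.1: (5R)-1-hydroxy-3,7-dimethoxy-5-methylphenanthrene-8,10(5H,9H)-dione with O5 and N6 joined through C2 (S) of a pyrrolidine whose N1 is N6 | COC1=C2N3CCC[C@@H]3O[C@]2(C)C2=C(CC(=O)c3c(O)cc(OC)cc32)C1=O | target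

Total step count: 12. Longest linear sequence: 11 steps (steps 1 to 5, then 7 to 12); step 6 is a one-step side branch.

The three steps most likely to fail

Step 8 (ring expansion). The amino group turns the cyclobutenone into a vinylogous amide, so ring opening may need temperatures at which the aminohydroquinone or the tert-butyl ester degrades, and any loss of torquoselectivity sends the ketene onto its own hydroxyl to a furanone. The fallback takes nitrogen out of the electrocyclic step. It sets out from bromide 11 (lithiated to 15 as in step 7) and dimethyl squarate 12, whose 1,2-adduct is 4-[4,5-bis(benzyloxy)-7-methoxynaphthalen-1-yl]-4-hydroxy-2,3-dimethoxycyclobut-2-en-1-one F1. This dialkoxy cyclobutenone, the most reliable substrate class for the ring expansion, is heated in toluene or p-xylene and oxidised with Ag2O to 1,10-bis(benzyloxy)-3,6,7-trimethoxyphenanthrene-5,8-dione F2. Addition–elimination of L-proline tert-butyl ester 13 (MeCN, rt) should then replace the C6 methoxy group, because C6 is β to the C8 carbonyl, the more electrophilic one (the C5 carbonyl sits in the bay and is conjugated with the C10 oxygen through C4b). This returns the route at quinone 19.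

Step 9 (methyl addition). The prolinate may discriminate the two faces of C5 poorly or favour the 5S epimer, and some attack at C8 is possible. The fallback changes the controlling element to its mirror image. It sets out from dimethyl squarate 12 and D-proline tert-butyl ester F3, which give tert-butyl (2R)-1-(2-methoxy-3,4-dioxocyclobut-1-en-1-yl)pyrrolidine-2-carboxylate F4. Aryllithium 15 adds to it to give the (2R) cyclobutenone carbinol F5, and thermolysis with Ag2O oxidation gives the (2R) quinone F6. Methyl addition then gives the (5R,2R) carbinol F7, which is the favoured epimer if the L series favours 5S, and buffered ester cleavage gives the (5R,2R) acid F8. Oxidative decarboxylation of F8 erases the proline carbon's configuration at the iminium stage, so the route is rejoined at N,O-acetal 24.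

Step 11 (oxidative decarboxylation). Lead tetraacetate may attack the electron-rich trialkoxynaphthalene or the enaminone in competition with ligand exchange at the carboxyl group, or the α-amino radical may be diverted before it is oxidised. The fallback is a non-oxidative Curtius degradation that sets out from acid 22. Diphenylphosphoryl azide and Et3N in toluene give the acyl azide F9, which rearranges with retention at 80 °C to the 2-isocyanatopyrrolidine F10. Hydrolysis in wet THF with acetic acid gives the geminal diamine, which loses ammonia to the same iminium 23 and closes to 24, where the route is rejoined.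

Further compounds
F1 | step 8 | 4-[4,5-bis(benzyloxy)-7-methoxynaphthalen-1-yl]-4-hydroxy-2,3-dimethoxycyclobut-2-en-1-one | COC1=C(OC)C(O)(c2ccc(OCc3ccccc3)c3c(OCc4ccccc4)cc(OC)cc23)C1=O
F2 | step 8 | 1,10-bis(benzyloxy)-3,6,7-trimethoxyphenanthrene-5,8-dione | COC1=C(OC)C(=O)c2c(cc(OCc3ccccc3)c3c(OCc4ccccc4)cc(OC)cc32)C1=O
F3 | step 9 | D-proline tert-butyl ester | CC(C)(C)OC(=O)[C@H]1CCCN1
F4 | step 9 | tert-butyl (2R)-1-(2-methoxy-3,4-dioxocyclobut-1-en-1-yl)pyrrolidine-2-carboxylate | COC1=C(N2CCC[C@@H]2C(=O)OC(C)(C)C)C(=O)C1=O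
F5 | step 9 | tert-butyl (2R)-1-{4-[4,5-bis(benzyloxy)-7-methoxynaphthalen-1-yl]-4-hydroxy-2-methoxy-3-oxocyclobut-1-en-1-yl}pyrrolidine-2-carboxylate | COC1=C(N2CCC[C@@H]2C(=O)OC(C)(C)C)C(O)(c2ccc(OCc3ccccc3)c3c(OCc4ccccc4)cc(OC)cc23)C1=O
F6 | step 9 | tert-butyl (2R)-1-[1,10-bis(benzyloxy)-3,7-dimethoxy-5,8-dioxo-5,8-dihydrophenanthren-6-yl]pyrrolidine-2-carboxylate | COC1=C(N2CCC[C@@H]2C(=O)OC(C)(C)C)C(=O)c2c(cc(OCc3ccccc3)c3c(OCc4ccccc4)cc(OC)cc32)C1=O
F7 | step 9 | tert-butyl (2R)-1-[(5R)-1,10-bis(benzyloxy)-5-hydroxy-3,7-dimethoxy-5-methyl-8-oxo-5,8-dihydrophenanthren-6-yl]pyrrolidine-2-carboxylate | COC1=C(N2CCC[C@@H]2C(=O)OC(C)(C)C)[C@](C)(O)c2c(cc(OCc3ccccc3)c3c(OCc4ccccc4)cc(OC)cc32)C1=O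
F8 | step 9 | (2R)-1-[(5R)-1,10-bis(benzyloxy)-5-hydroxy-3,7-dimethoxy-5-methyl-8-oxo-5,8-dihydrophenanthren-6-yl]pyrrolidine-2-carboxylic acid | COC1=C(N2CCC[C@@H]2C(O)=O)[C@](C)(O)c2c(cc(OCc3ccccc3)c3c(OCc4ccccc4)cc(OC)cc32)C1=O
F9 | step 11 | (2S)-1-[(5R)-1,10-bis(benzyloxy)-5-hydroxy-3,7-dimethoxy-5-methyl-8-oxo-5,8-dihydrophenanthren-6-yl]pyrrolidine-2-carbonyl azide | COC1=C(N2CCC[C@H]2C(=O)N=[N+]=[N-])[C@](C)(O)c2c(cc(OCc3ccccc3)c3c(OCc4ccccc4)cc(OC)cc32)C1=O
F10 | step 11 | (5R)-1,10-bis(benzyloxy)-5-hydroxy-6-(2-isocyanatopyrrolidin-1-yl)-3,7-dimethoxy-5-methylphenanthren-8(5H)-one (configuration at the pyrrolidine carbon retained) | COC1=C(N2CCC[C@H]2N=C=O)[C@](C)(O)c2c(cc(OCc3ccccc3)c3c(OCc4ccccc4)cc(OC)cc32)C1=O
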